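The numbers come from no measurement, and the outcome is calculated.

The coupling partner is the budget of this flask: each starting material lost costs one, and the second cycle draws on it as well.

    second substrate + free catalyst ⇌ catalyst intermediate B (K1 = 39.5 L mol⁻¹, k1 = 1310 L mol⁻¹ min⁻¹)
    coupling partner + catalyst intermediate A → free catalyst + target (k2 = 931 L mol⁻¹ min⁻¹)
    starting material + free catalyst ⇌ catalyst intermediate A (K3 = 6500 L mol⁻¹, k3 = 2710 L mol⁻¹ min⁻¹)
    coupling partner + catalyst intermediate B → free catalyst + second product (k4 = 3110 L mol⁻¹ min⁻¹)
    coupling partner + target → over-reaction product (k5 = 0.555 L mol⁻¹ min⁻¹)

starting material 0.020 M; second substrate 2.00 equiv (fed, over 25 min); coupling partner 0.700 equiv; free catalyst 0.2 mol%; time 8.0 h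

- part of the starting material gone at 8.0 h
- the target standing at 8.0 h, as a percentage of the starting material charged
- the over-reaction product standing at 8.0 h, as a percentage of the starting material charged

**The budget.** At 0.700 equiv per starting material the partner is your limiting reagent, and the charges allow 70.0% of target. So reckon conversion as that budget times the partner share, the part of the partner that passes through catalyst intermediate A and not through catalyst intermediate B.

**Binding extreme.** Suppose release is instant, so each bound catalyst couples at once. The two flows then stand as binding constant times concentration. At the charged [starting material] and [second substrate], the partner share is 50.8%. That gives a floor of 35.6% conversion. This is kinetic control.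

**Equilibrium extreme.** Suppose instead that both intermediates stand in equilibrium with free catalyst. Each flow is then release constant times equilibrium constant times concentration, the partner share is 96.1%, and the ceiling is 67.3%. This is thermodynamic control.

**Between them.** At its charge the partner releases intermediate A in 0.0767 min, faster than that intermediate falls apart, which takes 2.40 min. Catalyst intermediate B is released in 0.0230 min but falls apart in 0.0302 min, so it goes on to release only part of the time. Counting the odds of both intermediates at the charges, the partner share is 63.8%, so the flask starts well above the binding share. Release slows as [coupling partner] falls, which moves the flask toward the equilibrium extreme. My reckoning therefore puts conversion between floor and ceiling, and I leave out the feed and the fall of [starting material].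

**The forecast.** It gives 51% conversion, 46% target and 5% over-reaction product, with selectivity “moving toward the much more A-favouring equilibrium limit only as the partner runs out”.

**The result.** The flask gives 51.8% conversion, 47.1% target and 4.57% over-reaction product, all within the forecast's margin. It stops for want of partner, with 0% left: without that shrinking supply, conversion goes from 51.8% to 100%, and ten times the time still reads 51.8%. Its conversion is 74.0% of the budget, above 50.8% and below 96.1%. The neighbour flask with 5.00 equiv of second substrate has a floor of 20.5% and a ceiling of 63.5%, and it reads 42.8%.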